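I decided to rank the set-ups by one number, the capture number, before reckoning any yield.

    starting material → intermediate (k1 = 0.925 min⁻¹)
    partner + intermediate → product (k2 = 7.22 M⁻¹ min⁻¹)
    partner + product ⇌ idle adduct, settled at all times (K3 = 67 M⁻¹)

the same everywhere: starting material 17 mM
- birch: partner 1.50 equiv (fed, over 8.00 min); time 8.0 min; all but partner at the start; partner goes in evenly over 8.00 min, the run ends at 8.0 min
- elm: partner 1.50 equiv; time 8.0 min; everything together in a closed stirred flask, run for 8.0 min
- alder: partner 1.50 equiv; one stirred flow tank at steady state, fed with the mixture as stated, mean residence time 8.0 min
- cedar: partner 1.50 equiv; one stirred flow tank at steady state, fed with the mixture as stated, mean residence time 40.0 min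

- product is meant together with its idle adduct
- the stated concentrations are those of everything mixed, before any reaction; amounts are the same in each set-up
- the feed brings no volume worth counting
- run time (birch): 8.0 min

- the set-up with the highest amount of product at the outlet or at the end, in percent of the starting material put in ("none" if the first two lie within 2 percentage points) (birch / elm / alder / cedar / none)
- amount of product at the outlet or at the end, in percent of the starting material put in, birch
- amount of product at the outlet or at the end, in percent of the starting material put in, elm
- amount of product at the outlet or at the end, in percent of the starting material put in, alder
- amount of product at the outlet or at the end, in percent of the starting material put in, cedar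

- The capture number is the rate at which partner takes up one intermediate (second rate constant times c(partner)) divided by the rate of leaving (one over the time in the vessel), so the units cancel and the number is second rate constant times c(partner) times the time in the vessel; for cedar at the full charge of partner I made it 7.36.
- I compared the steps first: the rate constant with which the intermediate forms, 0.925 min⁻¹, is larger than the 0.184 min⁻¹ with which it is captured at the full charge of partner, so I took the second step as the rate-limiting step.
- For elm, with the partner in from the start, the number was 1.47, and I reckoned a product share of 77.1 %.
- For birch, even feeding gives about half of that partner on average over the run, which took my figure down to 52.1 %.
- For alder, I multiplied the share of starting material converted in a tank by N/(1+N), where N is the capture number, and got 52.5 %.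
- For cedar, the longer stay raised the same reckoning to 85.7 %, the highest of my figures.
- I let no partner be used up in these figures, although the second step and the idle adduct both draw it down, so I took them as high.
- The forecast was lower than my figures: 39.3 % for birch, 55.8 % for elm, 40.9 % for alder and 70.3 % for cedar, with cedar best, on the ground that “the slow partner-capture step sets the yield”.
- The simulation gave 39.3 % for birch, 55.8 % for elm, 41.0 % for alder and 70.4 % for cedar, so cedar came out highest. In cedar, c(partner) stood at 9.03 mM. That reading turned the capture number 7.36 into 2.61, and my tank reckoning then gave 70.4 % for cedar. In alder, c(partner) stood at 15.0 mM, which made the capture number 0.869, reckoned as product per intermediate, and the alder outlet held 41.0 % product against 47.1 % intermediate.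

The constants used here are invented; the flask was simulated.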